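**Plan**

- Retrosynthesis: the two methoxymethyl (MOM) ethers come off last. The C5′–C(CH3)2 bond is cut by a retro-Claisen to the C4′ O-prenyl ether, and the C4 ketone is traced back to a C4 carbinol. The C3–O and C4–O bonds are then cut together to the C3=C4 alkene of an isoflav-3-ene. That alkene is cut to a ketone/aldehyde pair, and the O1–C2 ether bond and the C1′–C(=O) bond finish the analysis.
- Forward: ring B is acylated (aryllithium plus chloro Weinreb amide), the chloroketone is joined to the ring-A salicylaldehyde through O1–C2, and ring C is closed by McMurry coupling. Dihydroxylation, C4 oxidation, desilylation, O-prenylation, Claisen rearrangement and MOM cleavage follow.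
- Enabling feature: C3 (tertiary carbinol carrying ring B) and C4 (ketone on ring A) are neighbouring oxygenated carbons of ring C. This is the pattern of a cis-3,4-diol made from the styrene-type C3=C4 bond of a 3-aryl-2H-chromene.
- Stereochemistry: the only stereocentre kept, C3 (R), comes from ligand-controlled osmylation with (DHQ)2PHAL. The C4 centre made with it is erased on oxidation, and C3, being fully substituted, cannot epimerise afterwards.

Key step: step 6

Remark: the target SMILES fixes C3 as R. Isoflavonoid numbering is used: rings A and C form the chromanone, ring B is the 3-aryl group with primed locants. The ring-B phenol is carried as a triisopropylsilyl (TIPS) ether and the ring-A phenols as MOM ethers.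

**Route**

Step 1
Reactants: 1 4-bromo-3-methoxyphenol
Product: 2 (4-bromo-3-methoxyphenoxy)triisopropylsilane
Conditions: TIPSCl, imidazole, DMF, rt
Reagents that add atoms: triisopropylsilyl chloride, CC(C)[Si](Cl)(C(C)C)C(C)C
Why: Imidazole-mediated O-silylation of a phenol; the bulky TIPS ether is chosen because it should survive aryllithium formation, carbonate base, low-valent titanium and osmylation, yet leave cleanly with fluoride.

Step 2
Reactants: 2 (4-bromo-3-methoxyphenoxy)triisopropylsilane; 3 2-chloro-N-methoxy-N-methylacetamide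
Product: 6 2-chloro-1-[2-methoxy-4-(triisopropylsilyloxy)phenyl]ethan-1-one, via aryllithium 4 (not isolated), via lithium hemiaminal adduct 5 (not isolated)
Conditions: n-BuLi, THF, −78 °C; then 3, −78 → −40 °C; 1 M HCl
Reagents that add atoms: none
Why: Bromine–lithium exchange followed by Weinreb ketone synthesis; the chelated tetrahedral adduct 5 should persist until the acidic quench, which prevents over-addition and keeps the C–Cl bond intact at low temperature.

Step 3
Reactants: 7 2,4,6-trihydroxybenzaldehyde
Product: 8 2-hydroxy-4,6-bis(methoxymethoxy)benzaldehyde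
Conditions: MOMCl (2.2 equiv), i-Pr2NEt, CH2Cl2, 0 °C → rt
Reagents that add atoms: chloromethyl methyl ether, COCCl
Why: Selective twofold O-alkylation (acetal ether formation); the hydroxyl left over is the one hydrogen-bonded to the formyl group, which is the least nucleophilic and is the one needed for the next step.

Step 4
Reactants: 6 2-chloro-1-[2-methoxy-4-(triisopropylsilyloxy)phenyl]ethan-1-one; 8 2-hydroxy-4,6-bis(methoxymethoxy)benzaldehyde
Product: 9 2-{2-[2-methoxy-4-(triisopropylsilyloxy)phenyl]-2-oxoethoxy}-4,6-bis(methoxymethoxy)benzaldehyde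
Conditions: K2CO3, NaI (cat.), acetone, rt
Reagents that add atoms: none
Why: Williamson ether synthesis with in situ Finkelstein activation of the α-chloroketone; room temperature is kept so that the aryloxy ketone should not go on to the Rap–Stoermer benzofuran condensation with the electron-rich aldehyde.

Step 5
Reactants: 9 2-{2-[2-methoxy-4-(triisopropylsilyloxy)phenyl]-2-oxoethoxy}-4,6-bis(methoxymethoxy)benzaldehyde
Product: 11 3-[2-methoxy-4-(triisopropylsilyloxy)phenyl]-5,7-bis(methoxymethoxy)-2H-chromene, via titanium pinacolate 10 (not isolated)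
Conditions: TiCl4, Zn, pyridine, THF, reflux; slow addition of 9
Reagents that add atoms: none
Why: Intramolecular McMurry coupling: low-valent titanium made from TiCl4 and Zn couples the aryl ketone and the aryl aldehyde through their ketyls to pinacolate 10 and deoxygenates it to the conjugated C3=C4 alkene; the six-membered ring and the stilbene-like product favour closure, and pyridine buffers the Lewis-acidic chlorides so the acetal and silyl ethers should persist.

Step 6
Reactants: 11 3-[2-methoxy-4-(triisopropylsilyloxy)phenyl]-5,7-bis(methoxymethoxy)-2H-chromene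
Product: 13 (3R,4S)-3-[2-methoxy-4-(triisopropylsilyloxy)phenyl]-5,7-bis(methoxymethoxy)chromane-3,4-diol, via osmate ester 12 (not isolated)
Conditions: OsO4 (1.1 equiv), (DHQ)2PHAL (1.2 equiv), CH2Cl2, −20 °C; then aq Na2SO3, rt
Reagents that add atoms: osmium tetroxide, O=[Os](=O)(=O)=O
Why: Ligand-bound OsO4 adds suprafacially across C3=C4 in a [3+2] cycloaddition to give the cyclic osmate ester 12, which sulfite cleaves reductively to the cis-diol, so the C3–O and C4–O bonds form on one face. The closest known reaction is the Sharpless asymmetric dihydroxylation in its stoichiometric-osmium form, established for trisubstituted aryl alkenes of the 1-arylcycloalkene type and for isoflav-3-enes. No ring is closed, since ring C is already in place. Both new stereocentres are controlled by the cinchona ligand: with (DHQ)2PHAL the alkene should bind with ring B in the aryl-binding quadrant and C4–H in the most hindered quadrant, so that osmium is delivered to the face that makes C3 R and C4 S, the cis relationship following from the concerted addition. The step needs enantiofacial selectivity and chemoselectivity; the first rests on the flat, conjugated, trisubstituted alkene fitting the ligand pocket, the second on C3=C4 being the only alkene in 11, because the dimethylallyl group is introduced later and ring B is carried as a silyl ether.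

Step 7
Reactants: 13 (3R,4S)-3-[2-methoxy-4-(triisopropylsilyloxy)phenyl]-5,7-bis(methoxymethoxy)chromane-3,4-diol
Product: 14 (3R)-3-hydroxy-3-[2-methoxy-4-(triisopropylsilyloxy)phenyl]-5,7-bis(methoxymethoxy)chroman-4-one
Conditions: IBX, DMSO, rt
Reagents that add atoms: none
Why: IBX oxidation of the secondary benzylic alcohol: in DMSO this reagent turns 1,2-diols into α-ketols without C–C cleavage, the tertiary C3 carbinol cannot be oxidised and carries no hydrogen so its R configuration is untouched, and the oxidation is placed before desilylation because IBX would attack a free phenol.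

Step 8
Reactants: 14 (3R)-3-hydroxy-3-[2-methoxy-4-(triisopropylsilyloxy)phenyl]-5,7-bis(methoxymethoxy)chroman-4-one
Product: 15 (3R)-3-hydroxy-3-(4-hydroxy-2-methoxyphenyl)-5,7-bis(methoxymethoxy)chroman-4-one
Conditions: Bu4NF, AcOH, THF, 0 °C → rt
Reagents that add atoms: none
Why: Fluoride-induced cleavage of the aryl silyl ether; acetic acid buffers the medium so that the tertiary α-ketol and the MOM ethers should be left alone.

Step 9
Reactants: 15 (3R)-3-hydroxy-3-(4-hydroxy-2-methoxyphenyl)-5,7-bis(methoxymethoxy)chroman-4-one; 16 prenyl bromide (1-bromo-3-methylbut-2-ene)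
Product: 17 (3R)-3-hydroxy-3-[2-methoxy-4-(3-methylbut-2-enyloxy)phenyl]-5,7-bis(methoxymethoxy)chroman-4-one
Conditions: K2CO3, acetone, 50 °C
Reagents that add atoms: none
Why: Williamson O-alkylation: the C4′ phenol is the only hydroxyl acidic enough for carbonate, so the phenoxide should displace the primary allylic bromide at oxygen while the tertiary alcohol stays free.

Step 10
Reactants: 17 (3R)-3-hydroxy-3-[2-methoxy-4-(3-methylbut-2-enyloxy)phenyl]-5,7-bis(methoxymethoxy)chroman-4-one
Product: 19 (3R)-3-hydroxy-3-[4-hydroxy-2-methoxy-5-(2-methylbut-3-en-2-yl)phenyl]-5,7-bis(methoxymethoxy)chroman-4-one, via ortho-dienone 18 (not isolated)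
Conditions: EtOH/H2O (4:1), 130 °C, sealed tube
Reagents that add atoms: none
Why: Aromatic Claisen rearrangement: the [3,3]-sigmatropic shift, accelerated by the protic aqueous medium, should deliver the allyl terminus with inversion to C5′ (the ortho carbon para to the methoxy group, whereas C3′ is flanked by two oxygens) to give dienone 18, which tautomerises to the phenol; this regiochemistry is the one known for 4-prenyloxy-2-methoxyaryl ethers, and C3 is not involved.

Step 11
Reactants: 19 (3R)-3-hydroxy-3-[4-hydroxy-2-methoxy-5-(2-methylbut-3-en-2-yl)phenyl]-5,7-bis(methoxymethoxy)chroman-4-one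
Product: 20 (3R)-3,5,7-trihydroxy-3-[4-hydroxy-2-methoxy-5-(2-methylbut-3-en-2-yl)phenyl]chroman-4-one
Conditions: HCl (3 M in MeOH), rt → 40 °C
Reagents that add atoms: none
Why: Acid-catalysed acetal cleavage (transacetalisation to methanol) should remove both MOM ethers, the 5-O group being assisted by the peri carbonyl; dilute acid near room temperature is chosen because ionisation of the tertiary benzylic carbinol is disfavoured by the adjacent carbonyl and ortho-(1,1-dimethylallyl)phenols are known to tolerate such conditions.

**Compound list**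

1 | 4-bromo-3-methoxyphenol | COc1cc(O)ccc1Br | starting material
2 | (4-bromo-3-methoxyphenoxy)triisopropylsilane | COc1cc(O[Si](C(C)C)(C(C)C)C(C)C)ccc1Br | intermediate
3 | 2-chloro-N-methoxy-N-methylacetamide | CON(C)C(=O)CCl | starting material
4 | [2-methoxy-4-(triisopropylsilyloxy)phenyl]lithium (aryllithium) | COc1cc(O[Si](C(C)C)(C(C)C)C(C)C)ccc1[Li] | intermediate
5 | lithium hemiaminal adduct of 4 and 3 (lithium alkoxide of the N-methoxy-N-methyl hemiaminal) | COc1cc(O[Si](C(C)C)(C(C)C)C(C)C)ccc1C(O[Li])(CCl)N(C)OC | intermediate
6 | 2-chloro-1-[2-methoxy-4-(triisopropylsilyloxy)phenyl]ethan-1-one | COc1cc(O[Si](C(C)C)(C(C)C)C(C)C)ccc1C(=O)CCl | intermediate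
7 | 2,4,6-trihydroxybenzaldehyde | O=Cc1c(O)cc(O)cc1O | starting material
8 | 2-hydroxy-4,6-bis(methoxymethoxy)benzaldehyde | COCOc1cc(O)c(C=O)c(OCOC)c1 | intermediate
9 | 2-{2-[2-methoxy-4-(triisopropylsilyloxy)phenyl]-2-oxoethoxy}-4,6-bis(methoxymethoxy)benzaldehyde | COc1cc(O[Si](C(C)C)(C(C)C)C(C)C)ccc1C(=O)COc1cc(OCOC)cc(OCOC)c1C=O | intermediate
10 | titanium pinacolate (cyclic titanium 3,4-diolate of the coupled chromane) | COc1cc(O[Si](C(C)C)(C(C)C)C(C)C)ccc1C12COc3cc(OCOC)cc(OCOC)c3C1O[Ti]O2 | intermediate
11 | 3-[2-methoxy-4-(triisopropylsilyloxy)phenyl]-5,7-bis(methoxymethoxy)-2H-chromene | COc1cc(O[Si](C(C)C)(C(C)C)C(C)C)ccc1C1=Cc2c(OCOC)cc(OCOC)cc2OC1 | intermediate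
12 | cyclic osmate ester of diol 13 (hexavalent osmium, dioxo) | COc1cc(O[Si](C(C)C)(C(C)C)C(C)C)ccc1[C@@]12COc3cc(OCOC)cc(OCOC)c3[C@@H]1O[Os](=O)(=O)O2 | intermediate
13 | (3R,4S)-3-[2-methoxy-4-(triisopropylsilyloxy)phenyl]-5,7-bis(methoxymethoxy)chromane-3,4-diol (cis) | COc1cc(O[Si](C(C)C)(C(C)C)C(C)C)ccc1[C@@]1(O)COc2cc(OCOC)cc(OCOC)c2[C@@H]1O | intermediate
14 | (3R)-3-hydroxy-3-[2-methoxy-4-(triisopropylsilyloxy)phenyl]-5,7-bis(methoxymethoxy)chroman-4-one | COc1cc(O[Si](C(C)C)(C(C)C)C(C)C)ccc1[C@@]1(O)COc2cc(OCOC)cc(OCOC)c2C1=O | intermediate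
15 | (3R)-3-hydroxy-3-(4-hydroxy-2-methoxyphenyl)-5,7-bis(methoxymethoxy)chroman-4-one | COc1cc(O)ccc1[C@@]1(O)COc2cc(OCOC)cc(OCOC)c2C1=O | intermediate
16 | prenyl bromide (1-bromo-3-methylbut-2-ene) | CC(C)=CCBr | starting material
17 | (3R)-3-hydroxy-3-[2-methoxy-4-(3-methylbut-2-enyloxy)phenyl]-5,7-bis(methoxymethoxy)chroman-4-one | COc1cc(OCC=C(C)C)ccc1[C@@]1(O)COc2cc(OCOC)cc(OCOC)c2C1=O | intermediate
18 | ortho-dienone: 3-methoxy-6-(2-methylbut-3-en-2-yl)cyclohexa-2,4-dien-1-one carrying the chromanone at C4 (ring-B C5′ sp3, configuration there undefined) | COC1=CC(=O)C(C(C)(C)C=C)C=C1[C@@]1(O)COc2cc(OCOC)cc(OCOC)c2C1=O | intermediate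
19 | (3R)-3-hydroxy-3-[4-hydroxy-2-methoxy-5-(2-methylbut-3-en-2-yl)phenyl]-5,7-bis(methoxymethoxy)chroman-4-one | C=CC(C)(C)c1cc([C@@]2(O)COc3cc(OCOC)cc(OCOC)c3C2=O)c(OC)cc1O | intermediate
20 | (3R)-3,5,7-trihydroxy-3-[4-hydroxy-2-methoxy-5-(2-methylbut-3-en-2-yl)phenyl]chroman-4-one | C=CC(C)(C)c1cc([C@@]2(O)COc3cc(O)cc(O)c3C2=O)c(OC)cc1O | target

**Count**

Total steps: 11. Longest linear sequence: 10 steps (steps 1, 2, 4–11, from 4-bromo-3-methoxyphenol); step 3 is a one-step branch.

**Steps most likely to fail**

Step 5 (McMurry closure of ring C). The ketyl of the aryl ketone may expel the ring-A phenoxide (reductive scission of the O1–C2 bond) faster than it couples. The reaction may also stop at the pinacol, or the acetal and silyl ethers may be lost to Lewis-acidic titanium and zinc chlorides. The fallback sets out from 9. Twofold Wittig methylenation (Ph3P=CH2 from Ph3PCH3Br and KOt-Bu, THF, 0 °C → rt) should convert both carbonyl groups into methylene groups and give the styrenyl 2-arylallyl ether (diene) F1. Ring-closing metathesis with the second-generation Grubbs catalyst (H2IMes)(PCy3)Cl2Ru=CHPh in toluene at 60–80 °C should then form C3=C4 with loss of ethene and rejoin the route at 11.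

Step 10 (Claisen rearrangement). The prenyl group may be lost by C–O cleavage, or it may migrate to C3′. The new ortho-(1,1-dimethylallyl)phenol may add to its own vinyl group, and the tertiary α-ketol may degrade at the temperature needed. The fallback sets out from 15 and replaces the sigmatropic shift by a cross-coupling. Ortho-bromination of the free phenol (NBS, cat. i-Pr2NH, CH2Cl2, 0 °C) should go to C5′, the position ortho to the hydroxyl and para to the methoxy group, giving the 5′-bromophenol F2; ring A is also activated and could compete. Suzuki–Miyaura coupling of F2 with 3-methylbut-2-enylboronic acid pinacol ester under branched-selective conditions (Pd(OAc)2, a bulky biarylphosphine chosen for attack through the γ-carbon, aq K3PO4, THF, 40 °C) should install the 2-methylbut-3-en-2-yl group and rejoin the route at 19.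

Step 11 (MOM cleavage). Acid may ionise the tertiary benzylic carbinol, leading to dehydration towards the isoflavone or to methanolysis, and may promote addition of the C4′ phenol to the vinyl group. The fallback sets out from 19 and avoids protic acid. TMSOTf with 2,2′-bipyridyl in CH2Cl2 at 0 °C should exchange the aryl MOM ethers for trimethylsilyl ethers and silylate the free hydroxyls, giving the tetrakis(trimethylsilyl) ether F3. Mild hydrolysis (dilute aqueous citric acid in MeOH, rt) should then release all four hydroxyls and arrive at 20.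

**Further compounds**

F1 | step 5 | 1-ethenyl-2-({2-[2-methoxy-4-(triisopropylsilyloxy)phenyl]prop-2-en-1-yl}oxy)-4,6-bis(methoxymethoxy)benzene | COc1cc(O[Si](C(C)C)(C(C)C)C(C)C)ccc1C(=C)COc1cc(OCOC)cc(OCOC)c1C=C
F2 | step 10 | (3R)-3-(5-bromo-4-hydroxy-2-methoxyphenyl)-3-hydroxy-5,7-bis(methoxymethoxy)chroman-4-one | COc1cc(O)c(Br)cc1[C@@]1(O)COc2cc(OCOC)cc(OCOC)c2C1=O
F3 | step 11 | (3R)-3-[2-methoxy-5-(2-methylbut-3-en-2-yl)-4-(trimethylsilyloxy)phenyl]-3,5,7-tris(trimethylsilyloxy)chroman-4-one | C=CC(C)(C)c1cc([C@@]2(O[Si](C)(C)C)COc3cc(O[Si](C)(C)C)cc(O[Si](C)(C)C)c3C2=O)c(OC)cc1O[Si](C)(C)C
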